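The constants are invented; what happens was integrated by code.

The trap in this flask was to put the charged reagent straight into the rate of step 3, although it is charged into the other phase.

    target ⇌ product in the second phase, rate k1*([target] - [product in the second phase]/K1) per volume of the first phase (K1 = 1.3, k1 = 4.3 min⁻¹)
    target → decomposed product (k2 = 0.059 min⁻¹)
    substrate + reagent in the reaction phase → target (k3 = 0.14 M⁻¹ min⁻¹)
    substrate ⇌ dormant form (K4 = 1.2, k4 = 0.029 min⁻¹)
    reagent in the reaction phase ⇌ reagent in the second phase, rate k5*([reagent in the reaction phase] - [reagent in the second phase]/K5) per volume of the first phase (K5 = 4.0, k5 = 0.83 min⁻¹)
    crystals ⇌ target, rate k6*(cs6 - [target]) while solid is left; crystals form when [target] > cs6 (cs6 = 14 mM, k6 = 0.78 min⁻¹)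
    substrate + target ⇌ idle adduct, settled at all times (K7 = 1.6 M⁻¹)

substrate 0.80 M; reagent in the second phase 2.40 M; time 80 min; volume of the second phase over the first 2.0

- percentages count the substrate that a species holds: one idle adduct counts as two
- target is meant together with its product in the second phase and crystals and idle adduct
- in the second phase: reagent in the second phase, product in the second phase; everything else is in the first
- charges count per volume of the first phase; a concentration in a rate is the amount of a species over the volume of its own phase; every rate counts per litre of the first phase
- solid, in amounts per volume of the solution: crystals
- in an amount of target, one idle adduct counts as one target
- run time (flask): 80 min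

* the target and product in the second phase and crystals and idle adduct together standing at 80 min, as a percentage of the substrate charged
* concentration of target in solution at 20 min, in percent of saturation
* the change that raises the amount of target and product in the second phase and crystals and idle adduct together at 80 min, in percent of the substrate charged most ("none" if none brings more than 2 percentage points) (winter / autumn / noon / dawn / none)
* amount of target and product in the second phase and crystals and idle adduct together at 80 min, in percent of the substrate charged, after noon

For each part of reagent in the reaction phase, the second phase holds 8.00 parts at balance, and transfer takes about 1.20 min, far shorter than the reaction time 18.6 min. So I took the unused reagent's portion in the reaction phase as 11.1%, and this reaction-phase share is what I carried. It gave [reagent in the reaction phase] = 0.267 M and a pseudo-first-order constant of 0.0373 min⁻¹.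

Substrate and dormant form relax towards their balance in 18.8 min, about as long as that reaction time, so a shared pool was only a crude assumption of mine; I still let it fall at that constant over 2.20. My first round converted 74.3%. Then I iterated: that conversion spends reagent, so I put the mean reagent level back in and got 69.6%. I held dissolved target above solubility by the mean making rate over the dissolution coefficient, 8.92 mM. Step 2 then cost 13.5%, which left 56.0% standing. My reckoning did not reach the saturation at 20 min.

Then I turned the settings. Noon changed nothing by hand, since transfer takes 0.233 min, far shorter than the run. Dawn shrank the excess and saved 2.6 percentage points. Winter added solubility and cost 8.3 points. Autumn kept the share but doubled the reagent, so two rounds gave 93.4%, then 91.8%. That left 76.6%, a gain of 21 points, more than dawn's.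

The forecast said 59% standing, somewhat above my figure, with 188% of saturation, autumn as the best change and 59% after noon, on the ground that “conversion is reagent-limited and competes with the slow substrate-to-dormant leak”.

The simulation gave 56.8%, 189% and 56.8% after noon, so the forecast held. Autumn brought 16 points, more than any other change, while dawn brought 1.8 points, winter −7 points and noon 0.012 points.

In the flask at 80 min the substrate's half-life by step 3 read 24 min, and the share, with the reagent used put back, gives 24.1 min; free dissolved target's half-life by step 2 read 12 min at 7.80 min, shorter than the run, while crystals held 49.3% of the charge at 80.0 min. In the neighbour flask read at 30 min, with 40.5% target and 5.14% decomposed product made, the share gives 0.226 M of reagent in the reaction phase, and that flask held 0.220 M.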